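**Retrosynthetic overview**
1. Macrocycle (closed last): the bond from ring A to its CH2 is made by Pd-catalysed ring-opening of a tethered cyclopropanol, whose three-membered ring is enlarged to the 15-membered ketone ring.
2. Cyclopropanol from a methyl ester (Kulinkovich; EtMgBr gives the two CH2 groups next to ring A); benzylic CH2 of ring B from an aryl ketone; free OH of ring B from an ortho-fluorine (SNAr).
3. Aryl bromide by late bromination of ring A para to OMe; diaryl ether by SNAr of catechol on the para-fluorine of a 2,4-difluoro-3-methoxyphenyl keto acid, then double O-methylation.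
4. Keto acid from lithiated 2,6-difluoroanisole and glutaric anhydride; 2,6-difluoroanisole from 1,3-difluorobenzene. Rings A and B are bought as benzenes; the macrocycle is the only ring formed.

Assumption: the target SMILES has no stereocentre and no stereo-defined double bond, so the route delivers the single achiral constitution shown; any planar chirality of the macrocycle is taken as conformationally mobile and is not controlled.

Labels: ring A is the ring with one OMe (from catechol); ring B is the ring with OH and OMe (from 1,3-difluorobenzene).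

**Route**

Step 1
Reactants: 1 1,3-difluorobenzene
Product: 5 2,6-difluoroanisole, via 2,6-difluorophenyllithium 2 (not isolated), via lithium (2,6-difluorophenyl)trimethoxyborate 3 (not isolated), via sodium 2,6-difluorophenoxide 4 (not isolated)
Conditions: n-BuLi, THF, −78 °C; B(OMe)3, −78 °C to rt; aq. NaOH, 30% H2O2, 0 °C to rt; then Me2SO4, 40 °C (one pot)
Reagents that add atoms: hydrogen peroxide OO; dimethyl sulfate COS(=O)(=O)OC
Why: Directed ortho-lithiation takes the C–H flanked by both fluorines (the most acidic site), and borylation/oxidation of the aryllithium followed by Williamson methylation of the phenoxide is a standard hydroxylation–etherification sequence; no stereocentre.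

Step 2
Reactants: 5 2,6-difluoroanisole; 6 glutaric anhydride
Product: 8 5-(2,4-difluoro-3-methoxyphenyl)-5-oxopentanoic acid, via 2,4-difluoro-3-methoxyphenyllithium 7 (not isolated)
Conditions: n-BuLi, THF, −78 °C, 1 h; cannulate into 6 (1.5 equiv), THF, −78 to 0 °C; aq. HCl
Reagents that add atoms: none
Why: Directed ortho-metalation next to fluorine (the only C–H ortho to a directing group) gives the aryllithium, which opens the cyclic anhydride to the keto carboxylate; inverse addition to excess anhydride at −78 °C limits a second addition and benzyne formation.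

Step 3
Reactants: 8 5-(2,4-difluoro-3-methoxyphenyl)-5-oxopentanoic acid; 9 catechol
Product: 11 methyl 5-[2-fluoro-3-methoxy-4-(2-methoxyphenoxy)phenyl]-5-oxopentanoate, via hydroxyphenoxy keto acid 10 (not isolated)
Conditions: 9 (2 equiv), K2CO3, DMSO, 70 °C, N2; then MeI (excess), rt
Reagents that add atoms: iodomethane CI
Why: SNAr (addition–elimination): potassium catecholate attacks the fluorine para to the ketone, which is conjugated to the carbonyl and less hindered than the ortho-fluorine (flanked by acyl and OMe), and MeI then methylates the remaining phenol and the carboxylate in the same pot (Williamson etherification and ester alkylation).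

Step 4
Reactants: 11 methyl 5-[2-fluoro-3-methoxy-4-(2-methoxyphenoxy)phenyl]-5-oxopentanoate
Product: 12 methyl 5-[4-(5-bromo-2-methoxyphenoxy)-2-fluoro-3-methoxyphenyl]-5-oxopentanoate
Conditions: NBS (1.05 equiv), MeCN, 0 °C to rt, dark
Reagents that add atoms: N-bromosuccinimide O=C1CCC(=O)N1Br
Why: Electrophilic aromatic bromination: ring A (two oxygen donors, no acceptor) is far more electron-rich than the acyl- and fluoro-deactivated ring B, and OMe out-directs the electron-poor aryloxy group, so bromine enters para to OMe.

Step 5
Reactants: 12 methyl 5-[4-(5-bromo-2-methoxyphenoxy)-2-fluoro-3-methoxyphenyl]-5-oxopentanoate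
Product: 14 methyl 5-[4-(5-bromo-2-methoxyphenoxy)-2-hydroxy-3-methoxyphenyl]-5-oxopentanoate, via O-aryl acetohydroxamate 13 (not isolated)
Conditions: acetohydroxamic acid (3 equiv), K2CO3 (5 equiv), DMSO, 80 °C; aq. NH4Cl
Reagents that add atoms: acetohydroxamic acid CC(=O)NO
Why: SNAr with a hydroxide surrogate: the ketone-activated ortho-fluorine is displaced by the hydroxamate oxygen and the O-aryl hydroxamate fragments by Lossen rearrangement to the phenoxide, under conditions that spare the methyl ester and the unactivated aryl bromide.

Step 6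
Reactants: 14 methyl 5-[4-(5-bromo-2-methoxyphenoxy)-2-hydroxy-3-methoxyphenyl]-5-oxopentanoate
Product: 16 methyl 5-[4-(5-bromo-2-methoxyphenoxy)-2-hydroxy-3-methoxyphenyl]pentanoate, via benzylic alcohol 15 (not isolated)
Conditions: Et3SiH (3 equiv), TFA, 0 °C to rt
Reagents that add atoms: none
Why: Ionic hydrogenation: the ortho-hydroxy, para-aryloxy aryl ketone is protonated and reduced twice by hydride transfer through a well-stabilised benzylic cation, while the ester, aryl bromide and diaryl ether do not react; the transient carbinol stereocentre is destroyed.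

Step 7
Reactants: 16 methyl 5-[4-(5-bromo-2-methoxyphenoxy)-2-hydroxy-3-methoxyphenyl]pentanoate; 17 ethylmagnesium bromide
Product: 18 1-{4-[4-(5-bromo-2-methoxyphenoxy)-2-hydroxy-3-methoxyphenyl]butyl}cyclopropan-1-ol
Conditions: Ti(OiPr)4 (30 mol %), THF, 0 °C to rt, 17 (4 equiv) added over 1 h; aq. NH4Cl
Reagents that add atoms: none
Why: Kulinkovich cyclopropanation: the titanacyclopropane formed from EtMgBr and Ti(OiPr)4 adds twice to the ester carbonyl as a 1,2-dicarbanion equivalent; one extra equivalent of EtMgBr masks the phenol as its magnesium salt and the aryl bromide is inert.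

Step 8
Reactants: 18 1-{4-[4-(5-bromo-2-methoxyphenoxy)-2-hydroxy-3-methoxyphenyl]butyl}cyclopropan-1-ol
Product: 19 juglanin A
Conditions: Pd(OAc)2 (10 mol %), XPhos (20 mol %), Cs2CO3 (2.5 equiv), toluene, 80 °C, 18 added by syringe pump to 2 mM
Reagents that add atoms: none
Why: Proposed new method: a ring-expanding macrocyclisation in which zerovalent palladium (from Pd(OAc)2/XPhos) inserts into the C–Br bond of ring A, the caesium cyclopropoxide replaces bromide on divalent palladium, strain-driven β-carbon elimination opens the three-membered ring to a 16-membered palladium homoenolate (the ketone is now in place) and C(sp2)–C(sp3) reductive elimination gives the 15-membered ring, so the cyclopropanol ring grows from 3 to 15 atoms by taking up the 12-atom diaryl ether tether; the irreversible, strain-releasing C–C cleavage follows a reversible alkoxide exchange, XPhos favours reductive elimination over β-hydride elimination, high dilution suppresses oligomers and the hindered phenoxide is a poor partner for C–O coupling; the closest known reaction type is the intermolecular Pd-catalysed cross-coupling of cyclopropanol-derived ketone homoenolates with aryl bromides (ring-opening arylation), which has not been shown as a macrocyclisation to a cyclophane; no stereocentre is formed.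

**Compound list**
1 | 1,3-difluorobenzene | Fc1cccc(F)c1 | starting material
2 | 2,6-difluorophenyllithium (not isolated) | [Li]c1c(F)cccc1F | intermediate
3 | lithium (2,6-difluorophenyl)trimethoxyborate (not isolated) | [Li+].CO[B-](OC)(OC)c1c(F)cccc1F | intermediate
4 | sodium 2,6-difluorophenoxide (not isolated) | [Na+].[O-]c1c(F)cccc1F | intermediate
5 | 2,6-difluoroanisole | COc1c(F)cccc1F | intermediate
6 | glutaric anhydride | O=C1CCCC(=O)O1 | starting material
7 | 2,4-difluoro-3-methoxyphenyllithium (not isolated) | [Li]c1ccc(F)c(OC)c1F | intermediate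
8 | 5-(2,4-difluoro-3-methoxyphenyl)-5-oxopentanoic acid | COc1c(F)ccc(C(=O)CCCC(=O)O)c1F | intermediate
9 | catechol | Oc1ccccc1O | starting material
10 | 5-[2-fluoro-4-(2-hydroxyphenoxy)-3-methoxyphenyl]-5-oxopentanoic acid (hydroxyphenoxy keto acid; present as its potassium salt; not isolated) | COc1c(Oc2ccccc2O)ccc(C(=O)CCCC(=O)O)c1F | intermediate
11 | methyl 5-[2-fluoro-3-methoxy-4-(2-methoxyphenoxy)phenyl]-5-oxopentanoate | COC(=O)CCCC(=O)c1ccc(Oc2ccccc2OC)c(OC)c1F | intermediate
12 | methyl 5-[4-(5-bromo-2-methoxyphenoxy)-2-fluoro-3-methoxyphenyl]-5-oxopentanoate | COC(=O)CCCC(=O)c1ccc(Oc2cc(Br)ccc2OC)c(OC)c1F | intermediate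
13 | methyl 5-[2-(acetamidooxy)-4-(5-bromo-2-methoxyphenoxy)-3-methoxyphenyl]-5-oxopentanoate (O-aryl acetohydroxamate; not isolated) | COC(=O)CCCC(=O)c1ccc(Oc2cc(Br)ccc2OC)c(OC)c1ONC(C)=O | intermediate
14 | methyl 5-[4-(5-bromo-2-methoxyphenoxy)-2-hydroxy-3-methoxyphenyl]-5-oxopentanoate | COC(=O)CCCC(=O)c1ccc(Oc2cc(Br)ccc2OC)c(OC)c1O | intermediate
15 | methyl 5-[4-(5-bromo-2-methoxyphenoxy)-2-hydroxy-3-methoxyphenyl]-5-hydroxypentanoate (benzylic alcohol; racemic; not isolated) | COC(=O)CCCC(O)c1ccc(Oc2cc(Br)ccc2OC)c(OC)c1O | intermediate
16 | methyl 5-[4-(5-bromo-2-methoxyphenoxy)-2-hydroxy-3-methoxyphenyl]pentanoate | COC(=O)CCCCc1ccc(Oc2cc(Br)ccc2OC)c(OC)c1O | intermediate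
17 | ethylmagnesium bromide | CC[Mg]Br | starting material
18 | 1-{4-[4-(5-bromo-2-methoxyphenoxy)-2-hydroxy-3-methoxyphenyl]butyl}cyclopropan-1-ol | COc1ccc(Br)cc1Oc1ccc(CCCCC2(O)CC2)c(O)c1OC | intermediate
19 | juglanin A (achiral as drawn) | COc1ccc2cc1Oc1ccc(c(O)c1OC)CCCCC(=O)CC2 | target

**Step count**
Total: 8 steps. Longest linear sequence: 8 steps (1 to 19).

**Three steps most likely to fail**

1. Step 8 (the new ring-expanding macrocyclisation). The risks are β-hydride elimination of the palladium homoenolate (giving an enone and debrominated arene) and oligomerisation. The fallback uses known chemistry, sets out from 18 and comes back at 19. Compound 18 is opened oxidatively with Pd(OAc)2, pyridine and O2 in toluene at 80 °C to the vinyl ketone 7-[4-(5-bromo-2-methoxyphenoxy)-2-hydroxy-3-methoxyphenyl]hept-1-en-3-one F1. An intramolecular Mizoroki–Heck reaction at high dilution (Pd(OAc)2, P(o-tol)3, Et3N, MeCN, 80 °C, 2 mM) then closes the ring to the macrocyclic enone (E)-dehydrojuglanin A F2, which has a trans C=C between the two chain carbons next to ring A. Hydrogenation of that C=C (H2, Pd/C, EtOAc, rt) gives 19.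

2. Step 5 (fluoride to hydroxyl on a ring already carrying two donors, with a methyl ester present). The risks are slow SNAr and partial loss of the ester. The fallback sets out from 12 and comes back at 16. KOH in DMSO/water at 100 °C displaces the fluoride and saponifies the ester to 5-[4-(5-bromo-2-methoxyphenoxy)-2-hydroxy-3-methoxyphenyl]-5-oxopentanoic acid F3. Et3SiH in TFA reduces the ketone to 5-[4-(5-bromo-2-methoxyphenoxy)-2-hydroxy-3-methoxyphenyl]pentanoic acid F4. Fischer esterification (MeOH, cat. H2SO4, reflux) gives 16.

3. Step 3 (mono-arylation of catechol, para versus ortho fluorine). The risks are double arylation or air oxidation of catecholate and some ortho substitution. The fallback sets out from 9 and 8 and comes back at 11. Catechol 9 is first mono-methylated (Me2SO4, aq. NaOH, distillation) to 2-methoxyphenol F5, a mono-functional and oxidation-stable nucleophile. F5 with K2CO3 in DMSO at 70 °C displaces the para-fluorine of 8 to give 5-[2-fluoro-3-methoxy-4-(2-methoxyphenoxy)phenyl]-5-oxopentanoic acid F6. MeI/K2CO3 in DMF then esterifies F6 to 11; any ortho isomer is removed by chromatography at this stage.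

**Further compounds**
F1 | step 8 | 7-[4-(5-bromo-2-methoxyphenoxy)-2-hydroxy-3-methoxyphenyl]hept-1-en-3-one | C=CC(=O)CCCCc1ccc(Oc2cc(Br)ccc2OC)c(OC)c1O
F2 | step 8 | (E)-dehydrojuglanin A (macrocyclic enone, trans C=C between the two chain carbons next to ring A) | COc1ccc2cc1Oc1ccc(c(O)c1OC)CCCCC(=O)/C=C/2
F3 | step 5 | 5-[4-(5-bromo-2-methoxyphenoxy)-2-hydroxy-3-methoxyphenyl]-5-oxopentanoic acid | OC(=O)CCCC(=O)c1ccc(Oc2cc(Br)ccc2OC)c(OC)c1O
F4 | step 5 | 5-[4-(5-bromo-2-methoxyphenoxy)-2-hydroxy-3-methoxyphenyl]pentanoic acid | OC(=O)CCCCc1ccc(Oc2cc(Br)ccc2OC)c(OC)c1O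
F5 | step 3 | 2-methoxyphenol | COc1ccccc1O
F6 | step 3 | 5-[2-fluoro-3-methoxy-4-(2-methoxyphenoxy)phenyl]-5-oxopentanoic acid | OC(=O)CCCC(=O)c1ccc(Oc2ccccc2OC)c(OC)c1F
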